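The pitfall in these runs is reading a falling substrate as a rising target. We have four flasks to rank at the end of their time, and three earlier runs to go on.

| flask | substrate | partner | reagent | temperature | remark | time |
|---|---|---|---|---|---|---|
| east | 0.016 M | 0.032 M | 0.024 M | 10 °C | run made earlier |  |
| west | 0.016 M | 0.045 M | 0.024 M | 25 °C | run made earlier |  |
| north-east | 0.016 M | 0.070 M | 0.024 M | 10 °C | run made earlier |  |
| alder | 0.016 M | 0.0320 M | 0.0240 M (fed, over 4.0 min) | 25 °C | all else is in the flask from the start; the feed brings no volume worth counting | 6.0 min |
| maple | 0.016 M | 0.0320 M | 0.0240 M | 25 °C | everything together at the start | 6.0 min |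
| birch | 0.016 M | 0.0320 M | 0.0240 M (fed, over 4.0 min) |  | the addition at 5 °C, then warmed to 25 °C; the feed brings no volume worth counting | 6.0 min |
| larch | 0.016 M (fed, over 4.0 min) | 0.0320 M | 0.0240 M | 25 °C | all else is in the flask from the start; the feed brings no volume worth counting | 6.0 min |

- east (time / min: target / %, substrate / %): 1.00: 0.4, 95.4; 2.00: 0.6, 93.4; 3.00: 0.6, 88.0; 4.00: 0.1, 86.2; 8.00: 1.2, 76.8; 12.0: 3.0, 70.5
- west (time / min: target / %, substrate / %): 0.667: 0.5, 90.8; 1.33: 0.3, 83.6; 2.00: 1.2, 78.7; 2.50: 1.6, 75.8; 3.00: 2.8, 71.2; 4.00: 5.1, 67.5
- north-east (time / min: target / %, substrate / %): 1.33: 0, 93.9; 3.00: 0, 90.3; 4.00: 0, 87.5; 5.00: 0.4, 84.4; 6.00: 1.4, 83.3; 8.00: 2.4, 80.7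

(each reading ± 0.5 percentage points)

- the best flask by amount of target, in percent of the substrate charged; "all alike" if 1.5 percentage points covers them all (alder / maple / birch / larch / all alike)
- amount of target at the end, in percent of the substrate charged, alder
- amount of target at the end, in percent of the substrate charged, maple
- amount of target at the end, in percent of the substrate charged, birch
- amount of target at the end, in percent of the substrate charged, larch

- amounts and yields of target count crystals too
- given per volume of solution although it is solid: crystals
- on the list of suspects stand: substrate + reagent -> open intermediate; crystals <-> target; partner -> decomposition product; reagent + partner -> second intermediate; open intermediate + second intermediate <-> target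

The west run looks contradictory: at 4.00 min substrate stands at 67.5%, yet target reads 5.1%, so 27.4% of the charge sits in neither peak. The rates clear this up. In its first interval the west run loses 9.2 percentage points of substrate and gains 0.5% of target, but in its last interval it loses 3.7 points and gains 2.3 points, so target is catching up.

That drift is what a coupling of two intermediates gives. Each starts from nothing and grows about as time, their product grows as its square, and target, which sums that product, grows as its cube. At a fixed substrate charge we therefore divide target by c(partner) and by the square of c(reagent), take the cube root, divide by time, and call the result the lag constant 3.13 M⁻¹ min⁻¹, with target as a fraction of the charge. Read from the last west reading, it gives 2.15% at 3.00 min, against a reading of 2.8%. For maple our own reckoning gives 12.2%, which we expect to be high, since it holds reagent undiminished. In alder and birch the fed reagent holds back both factors of the product, and in larch the fed substrate holds back one, over the 4.0 min of the feed, so we too pick maple.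

The forecast also says maple, but with a lower 7.5% for maple, then 5.8% for larch, 3.3% for alder and 1.4% for birch, on the ground that “Maple builds both soonest”.

The flasks give 9.08% for maple, 5.53% for larch, 3.96% for alder and 1.33% for birch, so maple leads.

    substrate + reagent → open intermediate (k = 0.110 M⁻¹ s⁻¹, Ea = 60.0 kJ mol⁻¹)
    crystals ⇌ target, rate k2*(cs2 - [target]) while solid is left; crystals form when [target] > cs2 (solubility = 4.90 mM, k = 0.120 s⁻¹)
    partner → decomposition product (k = 1.00 × 10⁻⁵ s⁻¹, Ea = 99.0 kJ mol⁻¹)
    reagent + partner → second intermediate (k = 0.0710 M⁻¹ s⁻¹, Ea = 46.0 kJ mol⁻¹)
    open intermediate + second intermediate ⇌ target (K = 2300 M⁻¹, k = 0.170 M⁻¹ s⁻¹, Ea = 67.0 kJ mol⁻¹, ΔH = 2.00 kJ mol⁻¹)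
    (constants at 25 °C)

Maple stands at 0.744 of our reckoning, with 32.3% of its reagent left at the end. Now take a neighbour of birch charged with 0.060 M of reagent. With the same lag constant, birch's own result makes it worth 2.86 min of maple's clock. Keeping that clock and raising c(reagent) gives the neighbour 8.32%. The neighbour holds 45.7% as open intermediate at the end, and its target stands at 6.18%.

The readings were generated by integration on assumed constants.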